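**Retrosynthetic overview**
1. Ring letters: the flavanone half is A (benzo), C (pyranone) and B (aryl); the flavone half is D (benzo), E (pyranone) and F (aryl). The plan rests on ring E. Its carbonyl carbon C4'' is bonded only to ring-D carbon C4a'' and to the two-carbon unit C3''=C2''. Ring E is therefore cut at C4a''–C4'', C4''–C3'' and O1''–C2'' into an aryl iodide, CO and 1-(benzyloxy)-4-ethynylbenzene.
2. Before iodination, ring D is a 2-aryl-5-(benzyloxy)resorcinol with a mirror plane through the C6–C8'' bond, so its two CH and its two OH are pairwise equivalent. After iodination the iodine has one free OH and one OBn as neighbours, so only the 8''-linked flavone can arise.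
3. C2 is set on a 6-arylchromone by rhodium-catalysed asymmetric 1,4-addition of an arylboronic acid. This irreversible C–C bond formation is preferred to a reversible chalcone closure.
4. The 6-linkage is fixed early by bromination beside the chelated OH of a phloroacetophenone ether, benzylation of that OH, and closure of ring C through the other, MOM-masked oxygen. The acetyl group is thus already in place at the Suzuki–Miyaura coupling, whose boronate comes from lithiation between two OMOM groups.
5. Benzyl is the lasting protecting group and is removed by neutral hydrogenolysis at the end. MOM masks only the three phenols freed on the way. Ring order: A and D are bought, then C (step 9, saturated in step 10), then E (step 13).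

Key step: step 13

Assumption: the SMILES fixes only C2. The hindered C6–C8'' bond becomes a stereogenic axis from 16 on and is left open, so both axial isomers count as the target, and 16 and 20–23 are handled as mixtures of the two.

**Step 1**
Reactants: 1 2,4,6-trihydroxyacetophenone
Product: 2 1-[4-(benzyloxy)-2,6-dihydroxyphenyl]ethanone
Conditions: BnBr (1.0 equiv), K2CO3 (1.0 equiv), DMF, rt
Reagents that add atoms: benzyl bromide, BrCc1ccccc1
Why: Williamson etherification, in which the 4-OH is the most acidic hydroxyl and the only one not tied to the acetyl oxygen by a hydrogen bond, so one equivalent of base and halide should alkylate it first.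

**Step 2**
Reactants: 2 1-[4-(benzyloxy)-2,6-dihydroxyphenyl]ethanone
Product: 3 1-[4-(benzyloxy)-2-hydroxy-6-(methoxymethoxy)phenyl]ethanone
Conditions: MOMCl (1.1 equiv), iPr2NEt (1.5 equiv), CH2Cl2, 0 °C to rt
Reagents that add atoms: chloromethyl methyl ether, COCCl
Why: O-alkylation with an acetal chloride, in which one of the two equivalent hydroxyls reacts and the remaining one is then locked in the hydrogen bond to C=O and resists a second alkylation under amine base.

**Step 3**
Reactants: 3 1-[4-(benzyloxy)-2-hydroxy-6-(methoxymethoxy)phenyl]ethanone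
Product: 4 1-[4-(benzyloxy)-3-bromo-2-hydroxy-6-(methoxymethoxy)phenyl]ethanone
Conditions: NBS (1.0 equiv), CH2Cl2, 0 °C, dark
Reagents that add atoms: N-bromosuccinimide, O=C1CCC(=O)N1Br
Why: Electrophilic aromatic bromination, which in 2-hydroxy-4,6-dialkoxyacetophenones goes to C3, the enol-like carbon beside the chelated hydroxyl, while NBS releases no acid that could harm the MOM ether.

**Step 4**
Reactants: 4 1-[4-(benzyloxy)-3-bromo-2-hydroxy-6-(methoxymethoxy)phenyl]ethanone
Product: 5 1-[2,4-bis(benzyloxy)-3-bromo-6-(methoxymethoxy)phenyl]ethanone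
Conditions: BnBr (1.3 equiv), K2CO3 (2 equiv), DMF, 60 °C
Reagents that add atoms: benzyl bromide, BrCc1ccccc1
Why: Williamson etherification under mild forcing caps the oxygen beside bromine (the later O5), so ring C can close only through the MOM-masked oxygen para to the future biaryl bond.

**Step 5**
Reactants: 6 phloroglucinol
Product: 7 3,5-bis(methoxymethoxy)phenol
Conditions: MOMCl (2.0 equiv), iPr2NEt (2.2 equiv), DMF, 0 °C to rt; chromatography
Reagents that add atoms: chloromethyl methyl ether, COCCl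
Why: Statistical O-alkylation of a threefold symmetric triphenol, with the diether separated from mono- and triether, which is acceptable for the first step of a short branch from a cheap material.

**Step 6**
Reactants: 7 3,5-bis(methoxymethoxy)phenol
Product: 8 1-(benzyloxy)-3,5-bis(methoxymethoxy)benzene
Conditions: BnBr (1.1 equiv), K2CO3 (1.5 equiv), DMF, rt
Reagents that add atoms: benzyl bromide, BrCc1ccccc1
Why: Williamson etherification of the single free phenol places the lasting benzyl group on the oxygen that becomes O5''.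

**Step 7**
Reactants: 8 1-(benzyloxy)-3,5-bis(methoxymethoxy)benzene
Product: 10 2-[4-(benzyloxy)-2,6-bis(methoxymethoxy)phenyl]-4,4,5,5-tetramethyl-1,3,2-dioxaborolane, via aryllithium 9 (not isolated)
Conditions: n-BuLi (1.1 equiv), THF, 0 °C; iPrOBpin (1.3 equiv), −78 °C to rt; then H2O
Reagents that add atoms: 2-isopropoxy-4,4,5,5-tetramethyl-1,3,2-dioxaborolane, CC(C)OB1OC(C)(C)C(C)(C)O1; n-butyllithium, [Li]CCCC (lithium of 9)
Why: Directed ortho-metalation removes the proton between the two chelating OMOM groups in preference to those beside OBn, and the aryllithium is trapped by the borate ester (borylation).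

**Step 8**
Reactants: 5 1-[2,4-bis(benzyloxy)-3-bromo-6-(methoxymethoxy)phenyl]ethanone; 10 2-[4-(benzyloxy)-2,6-bis(methoxymethoxy)phenyl]-4,4,5,5-tetramethyl-1,3,2-dioxaborolane
Product: 11 1-{2,4-bis(benzyloxy)-3-[4-(benzyloxy)-2,6-bis(methoxymethoxy)phenyl]-6-(methoxymethoxy)phenyl}ethanone
Conditions: Pd(OAc)2 (5 mol %), SPhos (10 mol %), K3PO4 (3 equiv), 10 (1.5 equiv), toluene–H2O 10:1, 100 °C
Reagents that add atoms: none
Why: Suzuki–Miyaura coupling, for which the bulky electron-rich biaryl monophosphine is suited to tetra-ortho-substituted biaryls, the four ortho groups are small alkoxy groups, and ketone, MOM and benzyl groups tolerate aqueous phosphate.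

**Step 9**
Reactants: 11 1-{2,4-bis(benzyloxy)-3-[4-(benzyloxy)-2,6-bis(methoxymethoxy)phenyl]-6-(methoxymethoxy)phenyl}ethanone
Product: 13 5,7-bis(benzyloxy)-6-[4-(benzyloxy)-2,6-dihydroxyphenyl]-4H-chromen-4-one, via enaminone 12 (not isolated)
Conditions: Me2NCH(OMe)2 (5 equiv), toluene, 110 °C; evaporate; then 2 M HCl, MeOH–THF, 50 °C
Reagents that add atoms: N,N-dimethylformamide dimethyl acetal, COC(OC)N(C)C
Why: Enaminone chromone synthesis, in which the methyl ketone condenses with the amide acetal and acid then frees the three MOM-masked phenols, of which only the one ortho to the enaminone carbonyl can displace dimethylamine (addition–elimination), so ring C closes through the oxygen para to the biaryl bond.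

**Step 10**
Reactants: 13 5,7-bis(benzyloxy)-6-[4-(benzyloxy)-2,6-dihydroxyphenyl]-4H-chromen-4-one; 14 4-(benzyloxy)phenylboronic acid
Product: 15 (2S)-5,7-bis(benzyloxy)-2-[4-(benzyloxy)phenyl]-6-[4-(benzyloxy)-2,6-dihydroxyphenyl]-2,3-dihydro-4H-chromen-4-one
Conditions: [RhCl(C2H4)2]2 (2.5 mol %), (S)-MeO-F12-BIPHEP [(S)-2,2'-bis{bis(3,4,5-trifluorophenyl)phosphino}-6,6'-dimethoxybiphenyl, 5.5 mol %], aq KOH (10 mol %), 14 (3 equiv), toluene–H2O 10:1, 25 °C
Reagents that add atoms: none
Why: Hayashi–Miyaura reaction (rhodium-catalysed asymmetric 1,4-addition of arylboronic acids to chromones, a known flavanone synthesis), in which aryl-rhodium carrying the (S)-configured electron-poor bisphosphine adds to the face of C2 that matches the (S)-ligand to (S)-3-arylcyclohexanone sense, which with the ranking O1 > aryl > C3 is 2S, and water protonates the rhodium enolate at room temperature before ring C can open.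

**Step 11**
Reactants: 15 (2S)-5,7-bis(benzyloxy)-2-[4-(benzyloxy)phenyl]-6-[4-(benzyloxy)-2,6-dihydroxyphenyl]-2,3-dihydro-4H-chromen-4-one
Product: 16 (2S)-5,7-bis(benzyloxy)-2-[4-(benzyloxy)phenyl]-6-[4-(benzyloxy)-2,6-dihydroxy-3-iodophenyl]-2,3-dihydro-4H-chromen-4-one
Conditions: NIS (1.0 equiv), MeCN–CH2Cl2, −20 to 0 °C, dark
Reagents that add atoms: N-iodosuccinimide, O=C1CCC(=O)N1I
Why: Electrophilic aromatic iodination, for which ring D (two free OH, no acyl group) is by far the most nucleophilic ring, its two open carbons are equivalent, and one equivalent of the neutral reagent at low temperature should stop at the mono-iodide without touching C2.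

**Step 12**
Reactants: 17 4-(benzyloxy)benzaldehyde
Product: 18 1-(benzyloxy)-4-ethynylbenzene
Conditions: MeC(O)C(N2)P(O)(OMe)2 (1.2 equiv), K2CO3 (2 equiv), MeOH, rt
Reagents that add atoms: dimethyl (1-diazo-2-oxopropyl)phosphonate, CC(=O)C(=[N+]=[N-])P(=O)(OC)OC
Why: Seyferth–Gilbert homologation in the Bestmann–Ohira variant turns a non-enolisable aryl aldehyde into the terminal alkyne in one operation through olefination, loss of nitrogen and 1,2-hydrogen shift.

**Step 13**
Reactants: 16 (2S)-5,7-bis(benzyloxy)-2-[4-(benzyloxy)phenyl]-6-[4-(benzyloxy)-2,6-dihydroxy-3-iodophenyl]-2,3-dihydro-4H-chromen-4-one; 18 1-(benzyloxy)-4-ethynylbenzene; 19 carbon monoxide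
Product: 22 (2S)-5,7-bis(benzyloxy)-2-[4-(benzyloxy)phenyl]-6-{5-(benzyloxy)-2-[4-(benzyloxy)phenyl]-7-hydroxy-4-oxo-4H-chromen-8-yl}-2,3-dihydro-4H-chromen-4-one, via ynone 20 (not isolated), via diethylamino enone 21 (not isolated)
Conditions: PdCl2(PPh3)2 (5 mol %), CO (5 bar), 18 (1.5 equiv), Et2NH (10 equiv), DMF, 55 °C
Reagents that add atoms: diethylamine, CCNCC (held only in 21, released again on ring closure)
Why: The divalent palladium precatalyst is reduced in the flask to zerovalent palladium, which inserts into the C–I bond of ring D; CO insertion gives an aroylpalladium iodide that takes up the amine-deprotonated alkyne and releases ynone 20 by reductive elimination (C4a''–C4'' and C4''–C3''). Diethylamine adds to the ynone to give the β-amino enone 21, and the hydroxyl on the neighbouring ring carbon attacks the amine-bearing carbon and expels the amine (O1''–C2''), a 6-endo addition–elimination that closes ring E. The closest known reaction is the palladium-catalysed carbonylative coupling of ortho-iodophenols with terminal arylacetylenes in secondary amines, a standard flavone synthesis. No stereocentre is formed and C2 is only carried through, which is why the temperature stays near 55 °C, no alkoxide or hydroxide is present, and O4' is benzylated so that ring C cannot open by a quinone-methide path. The step needs 6-endo rather than 5-exo closure (aurone), secured by the amine relay; carbonylative rather than direct alkynylation, secured by copper-free conditions under CO pressure; and the 8''-linked isomer, secured by the substrate because iodine has a single free hydroxyl neighbour (the other is OBn) and ring D was symmetric before iodination. The second hydroxyl of ring D lies para to the new acyl carbon, cannot reach the ynone, and ends as the free 7''-OH.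

**Step 14**
Reactants: 22 (2S)-5,7-bis(benzyloxy)-2-[4-(benzyloxy)phenyl]-6-{5-(benzyloxy)-2-[4-(benzyloxy)phenyl]-7-hydroxy-4-oxo-4H-chromen-8-yl}-2,3-dihydro-4H-chromen-4-one
Product: 23 (2S)-5,7-dihydroxy-6-[5,7-dihydroxy-2-(4-hydroxyphenyl)-4-oxo-4H-chromen-8-yl]-2-(4-hydroxyphenyl)-2,3-dihydro-4H-chromen-4-one (CNP0154104.1)
Conditions: H2 (1 atm), 10% Pd/C, THF–MeOH, rt, stopped when uptake ends
Reagents that add atoms: none
Why: Catalytic hydrogenolysis of the five aryl benzyl ethers runs under neutral conditions in which C2 cannot epimerise, and at 1 atm it should be much faster than reduction of the flavone C2''=C3'' bond, of the two ketones or of the benzylic C2–O1 bond.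

**Compound list**
1 | 2,4,6-trihydroxyacetophenone | CC(=O)c1c(O)cc(O)cc1O | starting material
2 | 1-[4-(benzyloxy)-2,6-dihydroxyphenyl]ethanone | CC(=O)c1c(O)cc(OCc2ccccc2)cc1O | intermediate
3 | 1-[4-(benzyloxy)-2-hydroxy-6-(methoxymethoxy)phenyl]ethanone | CC(=O)c1c(O)cc(OCc2ccccc2)cc1OCOC | intermediate
4 | 1-[4-(benzyloxy)-3-bromo-2-hydroxy-6-(methoxymethoxy)phenyl]ethanone | CC(=O)c1c(O)c(Br)c(OCc2ccccc2)cc1OCOC | intermediate
5 | 1-[2,4-bis(benzyloxy)-3-bromo-6-(methoxymethoxy)phenyl]ethanone | CC(=O)c1c(OCc2ccccc2)c(Br)c(OCc2ccccc2)cc1OCOC | intermediate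
6 | phloroglucinol | Oc1cc(O)cc(O)c1 | starting material
7 | 3,5-bis(methoxymethoxy)phenol | COCOc1cc(O)cc(OCOC)c1 | intermediate
8 | 1-(benzyloxy)-3,5-bis(methoxymethoxy)benzene | COCOc1cc(OCc2ccccc2)cc(OCOC)c1 | intermediate
9 | [4-(benzyloxy)-2,6-bis(methoxymethoxy)phenyl]lithium | [Li]c1c(OCOC)cc(OCc2ccccc2)cc1OCOC | intermediate
10 | 2-[4-(benzyloxy)-2,6-bis(methoxymethoxy)phenyl]-4,4,5,5-tetramethyl-1,3,2-dioxaborolane | COCOc1cc(OCc2ccccc2)cc(OCOC)c1B1OC(C)(C)C(C)(C)O1 | intermediate
11 | 1-{2,4-bis(benzyloxy)-3-[4-(benzyloxy)-2,6-bis(methoxymethoxy)phenyl]-6-(methoxymethoxy)phenyl}ethanone | CC(=O)c1c(OCOC)cc(OCc2ccccc2)c(-c2c(OCOC)cc(OCc3ccccc3)cc2OCOC)c1OCc1ccccc1 | intermediate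
12 | (E)-1-{2,4-bis(benzyloxy)-3-[4-(benzyloxy)-2,6-bis(methoxymethoxy)phenyl]-6-(methoxymethoxy)phenyl}-3-(dimethylamino)prop-2-en-1-one | CN(C)/C=C/C(=O)c1c(OCOC)cc(OCc2ccccc2)c(-c2c(OCOC)cc(OCc3ccccc3)cc2OCOC)c1OCc1ccccc1 | intermediate
13 | 5,7-bis(benzyloxy)-6-[4-(benzyloxy)-2,6-dihydroxyphenyl]-4H-chromen-4-one | O=c1ccoc2cc(OCc3ccccc3)c(-c3c(O)cc(OCc4ccccc4)cc3O)c(OCc3ccccc3)c12 | intermediate
14 | 4-(benzyloxy)phenylboronic acid | OB(O)c1ccc(OCc2ccccc2)cc1 | starting material
15 | (2S)-5,7-bis(benzyloxy)-2-[4-(benzyloxy)phenyl]-6-[4-(benzyloxy)-2,6-dihydroxyphenyl]-2,3-dihydro-4H-chromen-4-one | O=C1C[C@@H](c2ccc(OCc3ccccc3)cc2)Oc2cc(OCc3ccccc3)c(-c3c(O)cc(OCc4ccccc4)cc3O)c(OCc3ccccc3)c21 | intermediate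
16 | (2S)-5,7-bis(benzyloxy)-2-[4-(benzyloxy)phenyl]-6-[4-(benzyloxy)-2,6-dihydroxy-3-iodophenyl]-2,3-dihydro-4H-chromen-4-one | O=C1C[C@@H](c2ccc(OCc3ccccc3)cc2)Oc2cc(OCc3ccccc3)c(-c3c(O)cc(OCc4ccccc4)c(I)c3O)c(OCc3ccccc3)c21 | intermediate
17 | 4-(benzyloxy)benzaldehyde | O=Cc1ccc(OCc2ccccc2)cc1 | starting material
18 | 1-(benzyloxy)-4-ethynylbenzene | C#Cc1ccc(OCc2ccccc2)cc1 | intermediate
19 | carbon monoxide | [C-]#[O+] | starting material
20 | (2S)-5,7-bis(benzyloxy)-2-[4-(benzyloxy)phenyl]-6-(4-(benzyloxy)-3-{3-[4-(benzyloxy)phenyl]prop-2-ynoyl}-2,6-dihydroxyphenyl)-2,3-dihydro-4H-chromen-4-one | O=C1C[C@@H](c2ccc(OCc3ccccc3)cc2)Oc2cc(OCc3ccccc3)c(-c3c(O)cc(OCc4ccccc4)c(C(=O)C#Cc4ccc(OCc5ccccc5)cc4)c3O)c(OCc3ccccc3)c21 | intermediate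
21 | (2S)-5,7-bis(benzyloxy)-2-[4-(benzyloxy)phenyl]-6-(4-(benzyloxy)-3-{3-[4-(benzyloxy)phenyl]-3-(diethylamino)prop-2-enoyl}-2,6-dihydroxyphenyl)-2,3-dihydro-4H-chromen-4-one | O=C1C[C@@H](c2ccc(OCc3ccccc3)cc2)Oc2cc(OCc3ccccc3)c(-c3c(O)cc(OCc4ccccc4)c(C(=O)C=C(N(CC)CC)c4ccc(OCc5ccccc5)cc4)c3O)c(OCc3ccccc3)c21 | intermediate
22 | (2S)-5,7-bis(benzyloxy)-2-[4-(benzyloxy)phenyl]-6-{5-(benzyloxy)-2-[4-(benzyloxy)phenyl]-7-hydroxy-4-oxo-4H-chromen-8-yl}-2,3-dihydro-4H-chromen-4-one (penta-O-benzyl ether of the target, 7''-OH free) | O=C1C[C@@H](c2ccc(OCc3ccccc3)cc2)Oc2cc(OCc3ccccc3)c(-c3c(O)cc(OCc4ccccc4)c4c(=O)cc(-c5ccc(OCc6ccccc6)cc5)oc34)c(OCc3ccccc3)c21 | intermediate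
23 | (2S)-5,7-dihydroxy-6-[5,7-dihydroxy-2-(4-hydroxyphenyl)-4-oxo-4H-chromen-8-yl]-2-(4-hydroxyphenyl)-2,3-dihydro-4H-chromen-4-one (CNP0154104.1) | O=C1C[C@@H](c2ccc(O)cc2)Oc2cc(O)c(-c3c(O)cc(O)c4c(=O)cc(-c5ccc(O)cc5)oc34)c(O)c21 | target

**Total step count:** 14.
**Longest linear sequence:** 10 steps (1, 2, 3, 4, 8, 9, 10, 11, 13, 14).

**Steps most likely to fail**

**Step 13.**
- What may go wrong:
  - Oxidative addition into the electron-rich C–I bond, which has oxygen substituents on both sides, may be slow.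
  - Diethylamine may capture the aroylpalladium species and give an amide.
  - Prolonged contact of ring C with the amine may cause reversible ring opening and re-closure, with erosion of the configuration at C2.
- Fallback: the order of events is changed so that the annulation runs on achiral material. It sets out from 13 and comes back at 22.
  - Chromone 13 is iodinated with NIS as in step 11 to 5,7-bis(benzyloxy)-6-[4-(benzyloxy)-2,6-dihydroxy-3-iodophenyl]-4H-chromen-4-one F1.
  - This is annulated with 18 and 19 under PdCl2(PPh3)2 in neat Et2NH at 100–120 °C and 20 bar, conditions that no stereocentre forbids. An acid wash re-closes any chromone ring opened by the amine. The product is 5,7-bis(benzyloxy)-6-{5-(benzyloxy)-2-[4-(benzyloxy)phenyl]-7-hydroxy-4-oxo-4H-chromen-8-yl}-4H-chromen-4-one F2.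
  - The rhodium-catalysed addition of 14 from step 10 is then carried out last. Only the chromone of F2 has an unsubstituted C2, and the 2-aryl enone of ring E does not accept aryl-rhodium, so the product is 22.

**Step 8.**
- What may go wrong:
  - Protodeboronation of the 2,6-dioxygenated boronate in the basic aqueous medium may outrun transmetalation to the hindered arylpalladium species.
  - Arylation at the methyl ketone may compete.
- Fallback: a Negishi coupling, which needs neither base nor water. It sets out from 8 and comes back at 11.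
  - Aryllithium 9, made from 8 as in step 7, is transmetalated with ZnCl2 to [4-(benzyloxy)-2,6-bis(methoxymethoxy)phenyl]zinc chloride F3.
  - This is coupled with bromide 5 under Pd2(dba)3 and RuPhos in THF at 65 °C to give 11.

**Step 10.**
- What may go wrong:
  - Turnover may be slow on a chromone deactivated by two alkoxy donors.
  - The free phenols may protonate aryl-rhodium.
  - Aryloxide may be eliminated from the rhodium enolate, which opens ring C.
  - Facial selectivity may be poor.
- Fallback: chalcone closure followed by kinetic resolution. It sets out from 11 and 17 and comes back at 15.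
  - Claisen–Schmidt condensation (KOH, EtOH, rt) gives (E)-1-{2,4-bis(benzyloxy)-3-[4-(benzyloxy)-2,6-bis(methoxymethoxy)phenyl]-6-(methoxymethoxy)phenyl}-3-[4-(benzyloxy)phenyl]prop-2-en-1-one F4.
  - 2 M HCl in MeOH–THF at 50 °C frees the three phenols to (E)-1-{2,4-bis(benzyloxy)-3-[4-(benzyloxy)-2,6-dihydroxyphenyl]-6-hydroxyphenyl}-3-[4-(benzyloxy)phenyl]prop-2-en-1-one F5.
  - NaOAc in refluxing EtOH closes ring C by oxa-Michael addition to racemic 5,7-bis(benzyloxy)-2-[4-(benzyloxy)phenyl]-6-[4-(benzyloxy)-2,6-dihydroxyphenyl]-2,3-dihydro-4H-chromen-4-one F6.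
  - Noyori-type transfer hydrogenation with RuCl(p-cymene)[(R,R)-TsDPEN] in HCO2H–Et3N and EtOAc is stopped near half conversion. This catalyst gives 4R carbinols and flavanones are reduced to 2,4-cis alcohols, so the 2R enantiomer is the matched one. It is consumed to (2R,4R)-5,7-bis(benzyloxy)-2-[4-(benzyloxy)phenyl]-6-[4-(benzyloxy)-2,6-dihydroxyphenyl]-3,4-dihydro-2H-chromen-4-ol F7, and the unreacted ketone, separated by chromatography, is 15.

**Further compounds**
F1 | step 13 | 5,7-bis(benzyloxy)-6-[4-(benzyloxy)-2,6-dihydroxy-3-iodophenyl]-4H-chromen-4-one | O=c1ccoc2cc(OCc3ccccc3)c(-c3c(O)cc(OCc4ccccc4)c(I)c3O)c(OCc3ccccc3)c12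
F2 | step 13 | 5,7-bis(benzyloxy)-6-{5-(benzyloxy)-2-[4-(benzyloxy)phenyl]-7-hydroxy-4-oxo-4H-chromen-8-yl}-4H-chromen-4-one | O=c1ccoc2cc(OCc3ccccc3)c(-c3c(O)cc(OCc4ccccc4)c4c(=O)cc(-c5ccc(OCc6ccccc6)cc5)oc34)c(OCc3ccccc3)c12
F3 | step 8 | [4-(benzyloxy)-2,6-bis(methoxymethoxy)phenyl]zinc chloride | Cl[Zn]c1c(OCOC)cc(OCc2ccccc2)cc1OCOC
F4 | step 10 | (E)-1-{2,4-bis(benzyloxy)-3-[4-(benzyloxy)-2,6-bis(methoxymethoxy)phenyl]-6-(methoxymethoxy)phenyl}-3-[4-(benzyloxy)phenyl]prop-2-en-1-one | O=C(/C=C/c1ccc(OCc2ccccc2)cc1)c1c(OCOC)cc(OCc2ccccc2)c(-c2c(OCOC)cc(OCc3ccccc3)cc2OCOC)c1OCc1ccccc1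
F5 | step 10 | (E)-1-{2,4-bis(benzyloxy)-3-[4-(benzyloxy)-2,6-dihydroxyphenyl]-6-hydroxyphenyl}-3-[4-(benzyloxy)phenyl]prop-2-en-1-one | O=C(/C=C/c1ccc(OCc2ccccc2)cc1)c1c(O)cc(OCc2ccccc2)c(-c2c(O)cc(OCc3ccccc3)cc2O)c1OCc1ccccc1
F6 | step 10 | racemic 5,7-bis(benzyloxy)-2-[4-(benzyloxy)phenyl]-6-[4-(benzyloxy)-2,6-dihydroxyphenyl]-2,3-dihydro-4H-chromen-4-one | O=C1CC(c2ccc(OCc3ccccc3)cc2)Oc2cc(OCc3ccccc3)c(-c3c(O)cc(OCc4ccccc4)cc3O)c(OCc3ccccc3)c21
F7 | step 10 | (2R,4R)-5,7-bis(benzyloxy)-2-[4-(benzyloxy)phenyl]-6-[4-(benzyloxy)-2,6-dihydroxyphenyl]-3,4-dihydro-2H-chromen-4-ol | O[C@@H]1C[C@H](c2ccc(OCc3ccccc3)cc2)Oc2cc(OCc3ccccc3)c(-c3c(O)cc(OCc4ccccc4)cc3O)c(OCc3ccccc3)c21
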